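The constants of these flasks are hidden at this stage, so we start from the balance of the starting material.

| flask | starting material | temperature | remark | time |
|---|---|---|---|---|
| larch | 0.15 M | −20 °C | run made earlier |  |
| zeta | 0.10 M |  | at −20 °C throughout | 25 min |
| theta | 0.10 M |  | at −20 °C until 3.0 min, from then on at 0 °C | 6.0 min |

larch run (percent of the starting material charged)

| time / s | ring / % | starting material / % |
|---|---|---|
| 10.0 | 1.0 | 96.5 |
| 15.0 | 1.4 | 95.1 |
| 30.0 | 1.9 | 90.4 |
| 50.0 | 3.1 | 84.9 |
| 60.0 | 3.5 | 82.1 |
| 80.0 | 4.4 | 77.3 |
| 120 | 5.0 | 69.2 |

(each reading ± 0.3 percentage points)

- the analysis behind the earlier runs scatters by 0.3 percentage points, standard deviation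
- the earlier runs do not show what temperature does; that part of a forecast is a guess

- which of the two ends with the higher amount of ring, in percent of the starting material charged ("neither" if they lie within 2 percentage points) (zeta / theta / neither)
- ring at the end, in percent of the starting material charged, zeta
- ring at the end, in percent of the starting material charged, theta

What has reacted is either ring or something not measured. At the last larch reading, ring over starting material consumed gives 0.162; we call this the ring share, the selectivity to ring. At 30.0 s it read 0.198, higher, so holding it constant is a rough step. We then reckon ring as share times starting material consumed.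

Take the settings in turn. The amount falls from 0.15 M to 0.10 M. One concentration shows no order, but if a second-order loss runs beside ring formation, lower [starting material] raises the share. So our reckoning may run low.

Time acts through conversion. A second-order law through the last larch reading leaves 21.2 % in zeta, and first order leaves 1.00 %. We therefore put ring in zeta between 12.8 % and 16.0 %.

The earlier runs do not show what temperature does. Holding the share as a guess, the same two laws put theta without its warming at 7.65 % to 10.9 % ring after 6.0 min, less than in zeta. Warming should raise the conversion by an amount we cannot read, and full conversion at the held share gives 16.2 %. So we guess that theta draws level with zeta and expect neither, and that choice rests on the guess about temperature.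

The forecast also says neither, with 1.3 % for zeta and 1.3 % for theta, because it reads ring as “so it is an intermediate”. Our zeta is higher.

Zeta gives 15.3 % and theta 34.6 %, so theta ends higher.

    starting material → ring (k = 8.75 × 10⁻⁴ s⁻¹, Ea = 69.0 kJ mol⁻¹)
    2 starting material → open dimer (k = 0.00889 M⁻¹ s⁻¹, Ea = 38.0 kJ mol⁻¹)
    ring ⇌ isomer of the product (K = 2.00, k = 0.0118 s⁻¹, Ea = 69.0 kJ mol⁻¹, ΔH = −30.0 kJ mol⁻¹)
    (constants at −20 °C)

Theta held cold gives 8.90 %. The end share is 0.172 in zeta and 0.378 in theta. Neither flask is at rest: zeta holds 11 % starting material and theta 8.4 %. Spending that remainder at each flask's share gives zeta 17.2 % and theta 37.8 %. Left until 250 min, zeta reads 18.2 %. Theta reads 38.9 % at 10 min, and at 60.0 min it reads 39.4 %.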